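## Retrosynthetic overview

1. Feature: in ring C the ether oxygen O1 is bound to C8a of ring A. C8a is ortho to C4a, which carries the C4 ketone, and meta to the oxygenated C5 and C7. A fluoride on C8a is therefore a ketone-activated SNAr site, and O1–C8a is cut last, from a C2 carbinol whose configuration is already fixed.
2. Ring C is the only ring formed (step 15); rings A and B are bought as arenes. The (S)-β-hydroxy ketone comes from the (E)-chalcone by ligand-controlled Cu-catalysed β-borylation and C–B oxidation, and the chalcone from a Claisen–Schmidt condensation (C2=C3).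
3. C8–C1'' is made by Negishi coupling of a ring A aryl iodide with the alkylzinc reagent of the enantiopure side-chain iodide.
4. Ring A comes from symmetric 1-fluoro-3,5-dimethoxybenzene. Acylation, iodination and chelation-controlled demethylation fix acetyl (C4a), F (C8a), I (C8), OMe (C7) and OMOM (C5), with no metalation in the presence of an enolisable ketone.
5. In the side chain, an Evans deconjugative prenylation sets C2''. Epoxidation and LiAlH4 then turn only the trisubstituted alkene into the tertiary alcohol.

Key step: step 15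

Assumption: the (R,Sp) antipode of the ferrocenyl diphosphine in step 14 is taken to give (S)-22; the sense is checked on the first run by MTPA ester analysis of 23, and the equally available (S,Rp) antipode is used if it proves opposite.

## Route

Step 1
Reactants: 1 (S)-4-benzyl-1,3-oxazolidin-2-one; 2 3-methylbut-2-enoyl chloride
Product: 4 (4S)-4-benzyl-3-(3-methylbut-2-enoyl)-1,3-oxazolidin-2-one, via N-lithio oxazolidinone 3 (not isolated)
Conditions: n-BuLi, THF, −78 °C; then 2, −78 → 0 °C
Reagents that add atoms: n-butyllithium, [Li]CCCC (lithium, held only in 3)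
Why: N-acylation of the lithiated Evans oxazolidinone with an acid chloride is a standard acyl transfer and leaves the C4 stereocentre of the auxiliary untouched.

Step 2
Reactants: 4 (4S)-4-benzyl-3-(3-methylbut-2-enoyl)-1,3-oxazolidin-2-one; 5 1-bromo-3-methylbut-2-ene (prenyl bromide)
Product: 7 (4S)-4-benzyl-3-[(2S)-5-methyl-2-(prop-1-en-2-yl)hex-4-enoyl]-1,3-oxazolidin-2-one, via sodium (Z)-dienolate 6 (not isolated)
Conditions: NaHMDS (1.05 equiv), THF, −78 °C; then 5, −78 → −40 °C; cold NH4Cl quench
Reagents that add atoms: sodium hexamethyldisilazide, C[Si](C)(C)[N-][Si](C)(C)C.[Na+] (sodium, held only in 6)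
Why: Evans asymmetric alkylation in its deconjugative variant: γ-deprotonation of the s-cis enoyl imide gives the sodium-chelated (Z)-dienolate 6, which reacts with the allylic bromide at Cα on the face opposite the C4 benzyl group, so the future C2'' is set by auxiliary control (2S in the imide) and the minor diastereomer can be removed by chromatography.

Step 3
Reactants: 7 (4S)-4-benzyl-3-[(2S)-5-methyl-2-(prop-1-en-2-yl)hex-4-enoyl]-1,3-oxazolidin-2-one
Product: 8 (4S)-4-benzyl-3-{(2S)-2-[(3,3-dimethyloxiran-2-yl)methyl]-3-methylbut-3-enoyl}-1,3-oxazolidin-2-one (both epoxide epimers)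
Conditions: mCPBA (1.05 equiv), CH2Cl2, 0 °C
Reagents that add atoms: mCPBA, O=C(OO)c1cccc(Cl)c1
Why: Prilezhaev epoxidation is electrophilic and should take the trisubstituted alkene rather than the less substituted 1,1-disubstituted one next to the electron-poor imide, while the absence of a free hydroxyl group prevents opening of the epoxide to a tetrahydrofuran; the epoxide carbon forms as both epimers and loses its stereogenicity in step 4.

Step 4
Reactants: 8 epoxy imide
Product: 9 (2S)-5-methyl-2-(prop-1-en-2-yl)hexane-1,5-diol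
Conditions: LiAlH4 (excess), THF, 0 °C → rt; Rochelle salt work-up
Reagents that add atoms: none
Why: Hydride reduction with LiAlH4 cleaves the N-acyl oxazolidinone to the primary alcohol and opens the trisubstituted epoxide in SN2 fashion at its less substituted carbon, which gives the tertiary alcohol and a CH2 group and leaves C2 unchanged.

Step 5
Reactants: 9 (2S)-5-methyl-2-(prop-1-en-2-yl)hexane-1,5-diol
Product: 10 (5S)-5-(iodomethyl)-2,6-dimethylhept-6-en-2-ol
Conditions: I2, PPh3, imidazole, CH2Cl2, 0 °C
Reagents that add atoms: iodine, II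
Why: Appel-type iodination (Garegg–Samuelsson conditions) runs by SN2 displacement of an alkoxyphosphonium ion and is therefore selective for the primary hydroxyl group over the tertiary one, without touching the adjacent stereocentre.

Step 6
Reactants: 10 (5S)-5-(iodomethyl)-2,6-dimethylhept-6-en-2-ol
Product: 11 triethyl{[(5S)-5-(iodomethyl)-2,6-dimethylhept-6-en-2-yl]oxy}silane
Conditions: TESOTf, 2,6-lutidine, CH2Cl2, −78 → 0 °C
Reagents that add atoms: triethylsilyl triflate, CC[Si](CC)(CC)OS(=O)(=O)C(F)(F)F
Why: Silylation with a silyl triflate and a hindered pyridine base is the usual way to protect a tertiary alcohol, which must be masked before organozinc formation and the later base treatments.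

Step 7
Reactants: 12 1-fluoro-3,5-dimethoxybenzene
Product: 13 1-(2-fluoro-4,6-dimethoxyphenyl)ethan-1-one
Conditions: AcCl, AlCl3 (1.1 equiv), CH2Cl2, −10 → 0 °C
Reagents that add atoms: acetyl chloride, CC(=O)Cl
Why: Friedel–Crafts acylation should occur at one of the two symmetry-equivalent positions between F and OMe (para to one methoxy group, ortho to the other), because the only other free position is shielded by two flanking methoxy groups.

Step 8
Reactants: 13 1-(2-fluoro-4,6-dimethoxyphenyl)ethan-1-one
Product: 14 1-(2-fluoro-3-iodo-4,6-dimethoxyphenyl)ethan-1-one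
Conditions: NIS (1.05 equiv), TFA (cat.), MeCN, rt, dark
Reagents that add atoms: N-iodosuccinimide, O=C1CCC(=O)N1I
Why: Electrophilic aromatic iodination with acid-activated NIS should go to C3, which is para to the C6 methoxy group, ortho to the C4 methoxy group and flanked by the small fluorine, rather than to C5 between two methoxy groups, in line with the usual 4,6- rather than 2-substitution of resorcinol diethers.

Step 9
Reactants: 14 1-(2-fluoro-3-iodo-4,6-dimethoxyphenyl)ethan-1-one
Product: 15 1-(2-fluoro-6-hydroxy-3-iodo-4-methoxyphenyl)ethan-1-one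
Conditions: BCl3 (1.2 equiv), CH2Cl2, −78 → 0 °C; aq. work-up
Reagents that add atoms: none
Why: Chelation-controlled ether cleavage: BCl3 binds the ketone oxygen and removes only the methyl group of the ortho methoxy group that can close a six-membered boron chelate, which differentiates the future C5 oxygen from the C7 methyl ether.

Step 10
Reactants: 15 1-(2-fluoro-6-hydroxy-3-iodo-4-methoxyphenyl)ethan-1-one
Product: 16 1-[2-fluoro-3-iodo-4-methoxy-6-(methoxymethoxy)phenyl]ethan-1-one
Conditions: MOMCl, i-Pr2NEt, CH2Cl2, 0 °C → rt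
Reagents that add atoms: chloromethyl methyl ether, COCCl
Why: Williamson-type O-alkylation with MOMCl masks the acidic C5–OH, whose phenoxide would otherwise switch off the ketone as SNAr activator in step 15.

Step 11
Reactants: 11 side-chain iodide; 16 aryl iodide
Product: 18 1-{2-fluoro-4-methoxy-6-(methoxymethoxy)-3-[(2R)-5-methyl-2-(prop-1-en-2-yl)-5-(triethylsilyloxy)hexyl]phenyl}ethan-1-one, via alkylzinc iodide 17 (not isolated)
Conditions: 11, Zn dust (activated), LiCl, THF, 25–40 °C; then 16, Pd(OAc)2 (cat.), SPhos (cat.), THF, rt → 40 °C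
Reagents that add atoms: zinc, [Zn] (held only in 17)
Why: Negishi sp3–sp2 cross-coupling: LiCl-promoted zinc insertion into the primary iodide gives a ketone-tolerant alkylzinc, and a bulky biarylphosphine palladium catalyst couples it with the di-ortho-substituted aryl iodide with reductive elimination faster than β-hydride elimination, while C2'' is β to the metal and is not touched (its descriptor changes from S to R only because CH2–aryl ranks below isopropenyl).

Step 12
Reactants: 19 2,4-dihydroxybenzaldehyde
Product: 20 2,4-bis(methoxymethoxy)benzaldehyde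
Conditions: MOMCl (3 equiv), i-Pr2NEt (4 equiv), CH2Cl2, 0 °C → reflux
Reagents that add atoms: chloromethyl methyl ether, COCCl
Why: Double O-alkylation with MOMCl puts base-stable acetals on both phenols of ring B, so no phenoxide can later form ortho or para to C2.

Step 13
Reactants: 18 methyl ketone; 20 2,4-bis(methoxymethoxy)benzaldehyde
Product: 21 (E)-3-[2,4-bis(methoxymethoxy)phenyl]-1-{2-fluoro-4-methoxy-6-(methoxymethoxy)-3-[(2R)-5-methyl-2-(prop-1-en-2-yl)-5-(triethylsilyloxy)hexyl]phenyl}prop-2-en-1-one
Conditions: KOH, EtOH, 0 °C → rt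
Reagents that add atoms: none
Why: Claisen–Schmidt condensation (aldol addition, then E1cB dehydration) of a methyl ketone with a non-enolisable aldehyde gives the thermodynamically favoured (E)-enone, and the aryl fluoride should survive because external hydroxide or ethoxide lacks the intramolecular advantage used in step 15.

Step 14
Reactants: 21 (E)-chalcone
Product: 23 (3S)-3-[2,4-bis(methoxymethoxy)phenyl]-1-{2-fluoro-4-methoxy-6-(methoxymethoxy)-3-[(2R)-5-methyl-2-(prop-1-en-2-yl)-5-(triethylsilyloxy)hexyl]phenyl}-3-hydroxypropan-1-one, via (S)-β-boryl ketone 22 (not isolated)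
Conditions: CuCl (cat.), NaOt-Bu (cat.), (R)-1-[(Sp)-2-(diphenylphosphino)ferrocenyl]ethyldicyclohexylphosphine (cat.), B2pin2, MeOH (2 equiv), THF, rt; then NaBO3·4H2O, THF–H2O, rt
Reagents that add atoms: bis(pinacolato)diboron, CC1(C)OB(OC1(C)C)B1OC(C)(C)C(C)(C)O1 (boron, held only in 22); sodium perborate, [Na+].[O-]OB=O (the carbinol oxygen)
Why: Copper(I)-catalysed enantioselective conjugate borylation of an acyclic enone followed by stereoretentive C–B oxidation: the chiral diphosphine–Cu–Bpin complex adds to one face of the enone and sets C2 by ligand control, only the electron-poor alkene reacts so the isopropenyl group stays, and perborate replaces boron by oxygen with retention under nearly neutral conditions that spare the aldol.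

Step 15
Reactants: 23 (S)-β-hydroxy ketone
Product: 25 (2S)-2-[2,4-bis(methoxymethoxy)phenyl]-7-methoxy-5-(methoxymethoxy)-8-[(2R)-5-methyl-2-(prop-1-en-2-yl)-5-(triethylsilyloxy)hexyl]chroman-4-one, via potassium alkoxide 24 (not isolated)
Conditions: KHMDS (1.00 equiv), THF (dilute), −78 → −20 °C, warmed only until fluoride loss sets in; AcOH/THF quench at low temperature
Reagents that add atoms: potassium hexamethyldisilazide, C[Si](C)(C)[N-][Si](C)(C)C.[K+] (potassium, held only in 24)
Why: KHMDS takes the carbinol proton (kinetically faster than C3–H), alkoxide 24 adds to C8a to give a Meisenheimer anion whose charge rests on C8, C6 and above all on C4a and the C4 carbonyl oxygen, and expulsion of fluoride rearomatises ring A and leaves the O1–C8a bond. The closest known reaction type is the ketone-activated intramolecular SNAr O-arylation of ortho-fluoroaryl ketones that closes chromones, xanthones and chroman-4-ones. Ring C closes as a six-membered ring by a formally 6-endo-trig addition (the C8a=C4a bond that accepts the electrons lies inside the new ring) followed by elimination. No stereocentre is created: only the O–H and C8a–F bonds change, so C2 keeps its four ligands and its (S) configuration from step 14, and C2'' is remote. The step needs chemoselectivity for substitution over retro-aldol fragmentation, E1cB loss of the C2 oxygen and reopening of 25, and the substrate supplies the ortho ketone, ethers at C5 and C7 that stand meta to the attacked carbon and act only inductively, a tether that places the alkoxide beside C8a, and a single leaving group on ring A so that the side chain can only end up at C8. Exactly one equivalent of base with weakly chelating potassium is used because fragmentation runs through the O–metal–O chelate whereas substitution needs the open conformer, and because the base ends as insoluble KF, so 25 does not meet excess base.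

Step 16
Reactants: 25 protected flavanone
Product: 27 (2S)-2-(2,4-dihydroxyphenyl)-5-hydroxy-7-methoxy-8-[(2R)-5-methyl-2-(prop-1-en-2-yl)-5-(triethylsilyloxy)hexyl]chroman-4-one, via tris(trimethylsilyl) ether 26 (not isolated)
Conditions: TMSOTf (7 equiv), 2,2'-bipyridyl (10 equiv), MeCN, 0 °C → rt; then H2O, rt
Reagents that add atoms: trimethylsilyl triflate, C[Si](C)(C)OS(=O)(=O)C(F)(F)F (silicon, held only in 26)
Why: Silyl triflate/2,2'-bipyridyl cleavage of aromatic MOM ethers: the buffered silylating agent turns each ArO–CH2OMe into ArO–SiMe3 and a methoxymethylpyridinium salt and water then hydrolyses both, so no strong Brønsted acid meets the isopropenyl group, the tertiary silyl ether or the benzylic C2–O1 bond.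

Step 17
Reactants: 27 triethylsilyl ether of the target
Product: 28 (2S)-2-(2,4-dihydroxyphenyl)-5-hydroxy-8-[(2R)-5-hydroxy-5-methyl-2-(prop-1-en-2-yl)hexyl]-7-methoxychroman-4-one (CNP0106344.1)
Conditions: HF·pyridine, pyridine, THF, 0 °C → rt (plastic vessel)
Reagents that add atoms: none
Why: Fluoride-driven desilylation under buffered, weakly acidic conditions frees the tertiary alcohol without the ionising acid that would dehydrate it and without the base that would open ring C and racemise C2.

## Compound list

1 | (S)-4-benzyl-1,3-oxazolidin-2-one | O=C1N[C@@H](Cc2ccccc2)CO1 | starting material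
2 | 3-methylbut-2-enoyl chloride | CC(C)=CC(=O)Cl | starting material
3 | N-lithio (S)-4-benzyl-1,3-oxazolidin-2-one | O=C1N([Li])[C@@H](Cc2ccccc2)CO1 | intermediate
4 | (4S)-4-benzyl-3-(3-methylbut-2-enoyl)-1,3-oxazolidin-2-one | CC(C)=CC(=O)N1[C@@H](Cc2ccccc2)COC1=O | intermediate
5 | 1-bromo-3-methylbut-2-ene | CC(C)=CCBr | starting material
6 | sodium (Z)-dienolate of 4 | C=C(C)/C=C(\[O-])N1[C@@H](Cc2ccccc2)COC1=O.[Na+] | intermediate
7 | (4S)-4-benzyl-3-[(2S)-5-methyl-2-(prop-1-en-2-yl)hex-4-enoyl]-1,3-oxazolidin-2-one | C=C(C)[C@H](CC=C(C)C)C(=O)N1[C@@H](Cc2ccccc2)COC1=O | intermediate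
8 | (4S)-4-benzyl-3-{(2S)-2-[(3,3-dimethyloxiran-2-yl)methyl]-3-methylbut-3-enoyl}-1,3-oxazolidin-2-one, both epoxide epimers | C=C(C)[C@H](CC2OC2(C)C)C(=O)N1[C@@H](Cc3ccccc3)COC1=O | intermediate
9 | (2S)-5-methyl-2-(prop-1-en-2-yl)hexane-1,5-diol | C=C(C)[C@H](CCC(C)(C)O)CO | intermediate
10 | (5S)-5-(iodomethyl)-2,6-dimethylhept-6-en-2-ol | C=C(C)[C@H](CCC(C)(C)O)CI | intermediate
11 | triethyl{[(5S)-5-(iodomethyl)-2,6-dimethylhept-6-en-2-yl]oxy}silane | C=C(C)[C@H](CCC(C)(C)O[Si](CC)(CC)CC)CI | intermediate
12 | 1-fluoro-3,5-dimethoxybenzene | COc1cc(F)cc(OC)c1 | starting material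
13 | 1-(2-fluoro-4,6-dimethoxyphenyl)ethan-1-one | CC(=O)c1c(F)cc(OC)cc1OC | intermediate
14 | 1-(2-fluoro-3-iodo-4,6-dimethoxyphenyl)ethan-1-one | CC(=O)c1c(F)c(I)c(OC)cc1OC | intermediate
15 | 1-(2-fluoro-6-hydroxy-3-iodo-4-methoxyphenyl)ethan-1-one | CC(=O)c1c(F)c(I)c(OC)cc1O | intermediate
16 | 1-[2-fluoro-3-iodo-4-methoxy-6-(methoxymethoxy)phenyl]ethan-1-one | CC(=O)c1c(F)c(I)c(OC)cc1OCOC | intermediate
17 | {(2S)-5-methyl-2-(prop-1-en-2-yl)-5-(triethylsilyloxy)hexyl}zinc iodide | C=C(C)[C@H](CCC(C)(C)O[Si](CC)(CC)CC)C[Zn]I | intermediate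
18 | 1-{2-fluoro-4-methoxy-6-(methoxymethoxy)-3-[(2R)-5-methyl-2-(prop-1-en-2-yl)-5-(triethylsilyloxy)hexyl]phenyl}ethan-1-one | C=C(C)[C@H](CCC(C)(C)O[Si](CC)(CC)CC)Cc1c(OC)cc(OCOC)c(C(C)=O)c1F | intermediate
19 | 2,4-dihydroxybenzaldehyde | O=Cc1ccc(O)cc1O | starting material
20 | 2,4-bis(methoxymethoxy)benzaldehyde | O=Cc1ccc(OCOC)cc1OCOC | intermediate
21 | (E)-chalcone, (2''R) side chain | C=C(C)[C@H](CCC(C)(C)O[Si](CC)(CC)CC)Cc1c(OC)cc(OCOC)c(C(=O)/C=C/c2ccc(OCOC)cc2OCOC)c1F | intermediate
22 | (S)-β-(pinacolboryl) ketone | C=C(C)[C@H](CCC(C)(C)O[Si](CC)(CC)CC)Cc1c(OC)cc(OCOC)c(C(=O)C[C@H](B3OC(C)(C)C(C)(C)O3)c2ccc(OCOC)cc2OCOC)c1F | intermediate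
23 | (S)-β-hydroxy ketone, SNAr precursor | C=C(C)[C@H](CCC(C)(C)O[Si](CC)(CC)CC)Cc1c(OC)cc(OCOC)c(C(=O)C[C@H](O)c2ccc(OCOC)cc2OCOC)c1F | intermediate
24 | potassium alkoxide of 23 | C=C(C)[C@H](CCC(C)(C)O[Si](CC)(CC)CC)Cc1c(OC)cc(OCOC)c(C(=O)C[C@H]([O-])c2ccc(OCOC)cc2OCOC)c1F.[K+] | intermediate
25 | (2S,2''R)-flavanone, three MOM ethers and TES ether | C=C(C)[C@H](CCC(C)(C)O[Si](CC)(CC)CC)Cc1c(OC)cc(OCOC)c2c1O[C@H](c1ccc(OCOC)cc1OCOC)CC2=O | intermediate
26 | (2S,2''R)-flavanone, three aryl TMS ethers and TES ether | C=C(C)[C@H](CCC(C)(C)O[Si](CC)(CC)CC)Cc1c(OC)cc(O[Si](C)(C)C)c2c1O[C@H](c1ccc(O[Si](C)(C)C)cc1O[Si](C)(C)C)CC2=O | intermediate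
27 | (2S,2''R)-flavanone, free phenols, TES ether | C=C(C)[C@H](CCC(C)(C)O[Si](CC)(CC)CC)Cc1c(OC)cc(O)c2c1O[C@H](c1ccc(O)cc1O)CC2=O | intermediate
28 | (2S)-2-(2,4-dihydroxyphenyl)-5-hydroxy-8-[(2R)-5-hydroxy-5-methyl-2-(prop-1-en-2-yl)hexyl]-7-methoxychroman-4-one | C=C(C)[C@H](CCC(C)(C)O)Cc1c(OC)cc(O)c2c1O[C@H](c1ccc(O)cc1O)CC2=O | target

## Step count and risks

Total step count: 17. Longest linear sequence: 12 steps (steps 1–6, 11, 13–17).

**Step 15 (key step).**
- What may go wrong: the alkoxide may fragment by retro-aldol and recombine without facial control, which erodes C2. It may also lose the C2 oxygen by E1cB faster than it attacks the hindered aryl fluoride, whose carbonyl is twisted. Residual base may reopen ring C.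
- Fallback: it sets out from ketone 18 and comes back at flavanone 25. The O1–C8a bond is made on a robust enolate and C2 is set afterwards.
- Claisen formylation of 18 (HCO2Et, NaH, THF) gives the sodium hydroxymethylene ketone enolate F1. On warming in DMF this closes through its enolate oxygen by the same ketone-activated SNAr to the 2-unsubstituted chromone F2.
- In parallel, commercial 4-bromoresorcinol is protected (MOMCl, i-Pr2NEt) to 1-bromo-2,4-bis(methoxymethoxy)benzene F3. Bromine–lithium exchange (n-BuLi, THF, −78 °C) gives 2,4-bis(methoxymethoxy)phenyllithium F4. Quenching with B(Oi-Pr)3 and mild hydrolysis gives 2,4-bis(methoxymethoxy)phenylboronic acid F5.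
- Rhodium(I)-catalysed asymmetric 1,4-addition of F5 to F2 follows, with an electron-poor atropisomeric diphosphine in CH2Cl2–H2O at rt and no added base. It delivers 25 with C2 set by the ligand.

**Step 11.**
- What may go wrong: oxidative addition and transmetalation at the di-ortho-substituted iodide may be slow. β-Hydride elimination toward the allylic tertiary C–H, protodezincation, or skeletal rearrangement of the homoallyl radical during zinc insertion may compete.
- Fallback: it sets out from iodides 11 and 16 and comes back at ketone 18 by a B-alkyl Suzuki–Miyaura coupling. The nucleophile is made by polar halogen–lithium exchange instead of metal insertion.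
- t-BuLi (2 equiv, Et2O, −78 °C) converts 11 into the primary alkyllithium F6. B-Methoxy-9-BBN traps it as the lithium B-alkyl-B-methoxy-9-BBN borate F7. This borate is coupled with 16 using PdCl2(dppf) and aq. K3PO4 in DMF at rt.

**Step 14.**
- What may go wrong: facial selectivity may be poor, because the aroyl group is twisted out of conjugation and the β-aryl group is electron-rich and ortho-substituted. Insertion may be slow enough for ligand-free background borylation to compete. Dehydration may occur during the oxidation.
- Fallback: it sets out from chalcone 21 and comes back at aldol 23. Juliá–Colonna epoxidation (poly-D-leucine, urea–H2O2, DBU, THF) is nucleophilic and leaves the isolated alkene alone. It gives the trans-(αS,βR)-epoxy ketone F8.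
- Reductive cleavage of the Cα–O bond of F8 with sodium phenylselenide ((PhSe)2, NaBH4, EtOH, AcOH) keeps the Cβ–O bond and gives 23.

## Further compounds

F1 | step 15 | sodium (Z)-3-aryl-3-oxoprop-1-en-1-olate of 18 (hydroxymethylene ketone enolate) | C=C(C)[C@H](CCC(C)(C)O[Si](CC)(CC)CC)Cc1c(OC)cc(OCOC)c(C(=O)/C=C\[O-])c1F.[Na+]
F2 | step 15 | 7-methoxy-5-(methoxymethoxy)-8-[(2R)-5-methyl-2-(prop-1-en-2-yl)-5-(triethylsilyloxy)hexyl]-4H-chromen-4-one | C=C(C)[C@H](CCC(C)(C)O[Si](CC)(CC)CC)Cc1c(OC)cc(OCOC)c2c1OC=CC2=O
F3 | step 15 | 1-bromo-2,4-bis(methoxymethoxy)benzene | COCOc1ccc(Br)c(OCOC)c1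
F4 | step 15 | 2,4-bis(methoxymethoxy)phenyllithium | [Li]c1ccc(OCOC)cc1OCOC
F5 | step 15 | 2,4-bis(methoxymethoxy)phenylboronic acid | OB(O)c1ccc(OCOC)cc1OCOC
F6 | step 11 | (2S)-5-methyl-2-(prop-1-en-2-yl)-5-(triethylsilyloxy)hexyllithium | C=C(C)[C@H](CCC(C)(C)O[Si](CC)(CC)CC)C[Li]
F7 | step 11 | lithium B-alkyl-B-methoxy-9-borabicyclo[3.3.1]nonane borate | C=C(C)[C@H](CCC(C)(C)O[Si](CC)(CC)CC)C[B-]1(OC)C2CCCC1CCC2.[Li+]
F8 | step 14 | trans-(αS,βR)-epoxy ketone of chalcone 21 | C=C(C)[C@H](CCC(C)(C)O[Si](CC)(CC)CC)Cc1c(OC)cc(OCOC)c(C(=O)[C@H]3O[C@@H]3c2ccc(OCOC)cc2OCOC)c1F
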